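## The problem

Germacrane numbering is used throughout: ring carbons C1–C10 (C1 ketone, C4=C5 olefin, C6 lactone oxygen, C7 ring fusion, C8 ester, C10 carbinol), lactone carbons C11–C13, methyls C14 (on C10) and C15 (on C4). In this numbering target 27 is (6R,7R,8R,10R) with a 4Z olefin, and the lactone is trans-fused (H6 and H7 anti).

- **Ring.** The ten-membered carbocycle is costly to close in both enthalpy and entropy, and it carries a Z trisubstituted olefin whose geometry must be fixed before or during closure.
- **Stereocentres.** C6, C7 and C8 are contiguous, so the C6 carbinol can control C7 and C8 (directed epoxidation of an E C7=C8 olefin, then inversion at C7). C10 is a fully substituted carbinol isolated from C8 by the C9 methylene; it cannot be relayed reliably and should come from the chiral pool.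
- **Sensitive groups.** The α-methylene lactone is a Michael and Heck acceptor and must arrive late. The tertiary α-ketol (C1/C10) is prone to α-ketol rearrangement. The C8 ester sits 1,3 to the free C10 hydroxyl (acyl migration) and the lactone can move to O8 under base. The lactone oxygen at C6 is allylic.
- **Feature that the plan exploits.** Inside the ring the chain C1(=O)–C2H2–C3H2–C4(sp2)=C5 is a ketone whose β-carbon is bonded to an olefinic carbon. This is the retron of a ketone homoenolate coupled with an alkenyl halide. C1, C2 and C3 can therefore be a 1-substituted cyclopropanol built on C1, and the α-hydroxy-carbonyl pair C10/C1 with its methyl (C14) is the carbon skeleton of lactic acid.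

## Retrosynthesis

**27 from 25.** The isovalerate is cut first (C8–O acyl bond), leaving diol 25 and anhydride 26. The forward reaction must acylate the secondary C8 hydroxyl and leave the hindered tertiary C10 hydroxyl alone. The ester comes last so that no step after it uses base strong enough for acyl migration.

**25 from 23.** The lactone C7–C11 bond and the C11=C13 olefin are cut together. The precursor is the (diethoxyphosphoryl)acetate 23 of epoxy alcohol 21. The tethered carbanion opens the epoxide at C7 (5-exo, inversion), leaves the C8 oxygen in place with retention, and the resulting phosphonate enolate 24 is methylenated with formaldehyde. Compared with an intermolecular lactone annulation, the tether fixes the regiochemistry (C7, not C8) and gives the trans lactone by SN2 geometry. The ester of 23 is made from 21 and acid 22.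

**21 from 20.** The epoxide is cut back to the E C7=C8 olefin of dienol 20. The forward step is a hydroxyl-directed asymmetric epoxidation in which C6 and the tartrate reinforce each other, so C6 alone controls C7 and C8. The epoxide is made after ring closure because a free cyclopropanol four atoms from an epoxide would close a tetrahydrofuran.

**20 from 18 (key disconnection).** The ring is cut at C3–C4. The precursor is the open-chain alkenyl iodide 18, which carries a cyclopropanol on C10. Palladium inserts into C4–I, the cyclopropanol opens by β-carbon elimination to the homoenolate (palladacycle 19), and reductive elimination closes the ring.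

- Against the neighbouring cuts (C6–C7, C4=C5, C1–C10): no stereocentre is formed at the closure site, the Z geometry is stored in the iodide and carried over stereospecifically, and the C1 ketone appears without any redox or protecting-group step.
- The precursor has only two stereocentres (C6, C10).
- The lactone does not yet exist, so the alkenylpalladium has no acrylate or phosphonate carbanion nearby to trap it.

**18 from 10 and 14.** After removal of two silyl groups (17 to 18), the chain is cut at C6–C7 into alkyne 10 and enal 14. The forward reaction is hydroboration of 10, boron–zinc exchange and catalytic asymmetric alkenylzinc addition to 14. This joins the fragments, makes the E C7=C8 olefin and sets C6 by reagent control.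

**10 from 1, 2 and 4.** The cyclopropane is cut to the silyl enol ether 9 (C3 from diiodomethane), 9 to methyl ketone 8 (C2 from methyllithium), and 8 to dioxolanone 6. Dioxolanone 6 comes from alkylation of the lactic acid acetal 3 (from 1 and 2) with propargyl bromide 4 via enolate 5, which sets C10 by self-regeneration of the lactic acid stereocentre.

**14 from 11.** The Z iodo enal comes from but-2-yn-1-ol 11 by directed trans-hydroalumination/iodination (13) and oxidation.

## Roads not taken

**Alternative 1:** (the most obvious) Cut C6–C7 and the lactone C–O bond. The forward key step is an intramolecular 2-(alkoxycarbonyl)allylation of an aldehyde, CrCl2-mediated (Nozaki–Hiyama–Kishi) or zinc-mediated (Barbier), on bromo ester aldehyde A1, which closes the carbocycle and the lactone together. The chosen plan is better for these reasons: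

- In A1 the allylmetal carbon C7 is 1,5 to the C1 ketone, so five-membered carbocyclization competes with ten-membered closure unless the ketone is masked.
- C6 and C7 would be set in a macrocyclic transition state whose syn/anti and facial sense (relative to C8) cannot be designed.
- A1 needs a Z enal carried through a long linear sequence.

**Alternative 2:** Cut the C4=C5 olefin. The forward key step is ring-closing metathesis of diene A2 with a second-generation Grubbs catalyst. It would have to form a trisubstituted olefin in a strained ten-membered ring from a 1,1-disubstituted olefin and an allylic-oxygenated vinyl group. The acrylate olefin of the lactone competes, and the Z geometry would depend on ring thermodynamics. The chosen plan transfers the Z geometry stereospecifically from iodide 13.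

**Alternative 3:** Cut the C1 and C10 oxygens back to a C1=C10 olefin (biomimetic). The forward key step is late epoxidation of heliangolide diene A3 to epoxide A4, followed by Kornblum-type oxidation to the ketol. Three olefins compete, and the C10 configuration would be decided by the conformer population of the macrocycle. A3 still contains the whole ten-membered ring, so the ring problem is only postponed. The chosen plan takes C10 and the ketol pattern from lactic acid.

Key step: step 10

## Route

Step 1
Reactants: 1 (S)-lactic acid; 2 pivalaldehyde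
Product: 3 (2S,5S)-2-tert-butyl-5-methyl-1,3-dioxolan-4-one
Conditions: cat. TsOH, cat. H2SO4, pentane, reflux with water separator; cis isomer crystallized from pentane at −78 °C
Reagents that add atoms: none
Why: Acid-catalysed acetalization; the lactic acid stereocentre (future C10) induces the acetal centre, and the cis isomer should be the major, crystalline product.

Step 2
Reactants: 3 (2S,5S)-2-tert-butyl-5-methyl-1,3-dioxolan-4-one; 4 propargyl bromide
Product: 6 (2S,5R)-2-tert-butyl-5-methyl-5-(prop-2-yn-1-yl)-1,3-dioxolan-4-one, via lithium enolate 5 (not isolated)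
Conditions: LiN(iPr)2, THF, −78 °C; then 4, −78 to −30 °C
Reagents that add atoms: none
Why: Self-regeneration of stereocentres: enolate 5 is alkylated anti to the tert-butyl group, so the propargyl group (C9, C8, C7) replaces hydrogen with overall retention and sets the quaternary C10 centre.

Step 3
Reactants: 6 (2S,5R)-2-tert-butyl-5-methyl-5-(prop-2-yn-1-yl)-1,3-dioxolan-4-one
Product: 8 (3R)-3-hydroxy-3-methylhex-5-yn-2-one, via dilithio hemiketal 7 (not isolated)
Conditions: MeLi (2.2 equiv), THF, −78 °C; H2O quench at −78 °C
Reagents that add atoms: methyllithium, [Li]C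
Why: Mono-addition of an organolithium to a lactone carbonyl: one equivalent deprotonates the alkyne, the second adds to C1, and the cyclic hemiketal 7 should persist at −78 °C so that ketone 8 and pivalaldehyde are released only on quench; the methyl group becomes C2.

Step 4
Reactants: 8 (3R)-3-hydroxy-3-methylhex-5-yn-2-one
Product: 9 (3R)-3-methyl-2,3-bis(triethylsilyloxy)hex-1-en-5-yne
Conditions: TESOTf (2.5 equiv), Et3N, CH2Cl2, −78 to 0 °C
Reagents that add atoms: triethylsilyl trifluoromethanesulfonate, CC[Si](CC)(CC)OS(=O)(=O)C(F)(F)F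
Why: Soft enolization with O-silylation; the ketone can enolize only towards the methyl group because C10 is fully substituted, and the tertiary hydroxyl is silylated in the same operation.

Step 5
Reactants: 9 (3R)-3-methyl-2,3-bis(triethylsilyloxy)hex-1-en-5-yne
Product: 10 triethyl({1-[(2R)-2-(triethylsilyloxy)pent-4-yn-2-yl]cyclopropyl}oxy)silane
Conditions: Et2Zn, CH2I2, CH2Cl2, 0 °C to rt
Reagents that add atoms: diiodomethane, C(I)I
Why: Simmons–Smith cyclopropanation (Furukawa variant) of a silyl enol ether; the electron-rich enol ether reacts and the alkyne does not; the new CH2 is C3.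

Step 6
Reactants: 11 but-2-yn-1-ol
Product: 13 (2Z)-3-iodobut-2-en-1-ol, via cyclic alkenylalanate 12 (not isolated)
Conditions: NaAlH2(OCH2CH2OCH3)2, THF, 0 °C to rt; then I2, −78 to 0 °C
Reagents that add atoms: iodine, [I][I]
Why: Hydroxyl-directed trans-hydroalumination puts aluminium on the distal alkyne carbon inside the five-membered alanate 12; iodinolysis with retention gives the Z iodide, in which iodine marks the place of C3.

Step 7
Reactants: 13 (2Z)-3-iodobut-2-en-1-ol
Product: 14 (2Z)-3-iodobut-2-enal
Conditions: MnO2, CH2Cl2, rt; filtered and used as a solution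
Reagents that add atoms: none
Why: Allylic oxidation on manganese dioxide under neutral conditions, which should preserve the Z geometry of the sensitive β-iodo enal.

Step 8
Reactants: 10 triethyl({1-[(2R)-2-(triethylsilyloxy)pent-4-yn-2-yl]cyclopropyl}oxy)silane; 14 (2Z)-3-iodobut-2-enal
Product: 17 (2Z,4S,5E,8R)-2-iodo-8-(triethylsilyloxy)-8-[1-(triethylsilyloxy)cyclopropyl]nona-2,5-dien-4-ol, via alkenylborane 15 (not isolated), via alkenylzinc 16 (not isolated)
Conditions: 10, Cy2BH, PhMe, 0 °C to rt; Me2Zn, −78 °C; (−)-MIB [(2S)-3-exo-morpholinoisoborneol, 10 mol%]; 14, −30 to −10 °C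
Reagents that add atoms: none
Why: Catalytic asymmetric alkenylzinc addition: syn hydroboration gives E alkenylborane 15, boron–zinc exchange gives 16, and the amino alcohol–zinc catalyst should deliver the alkenyl group to the Si face of 14 (the sense of this ligand with unsaturated aldehydes), setting C6 as 4S in 17 and joining the fragments at C6–C7 with an E C7=C8 olefin.

Step 9
Reactants: 17 (2Z,4S,5E,8R)-2-iodo-8-(triethylsilyloxy)-8-[1-(triethylsilyloxy)cyclopropyl]nona-2,5-dien-4-ol
Product: 18 (2Z,4S,5E,8R)-8-(1-hydroxycyclopropyl)-2-iodonona-2,5-diene-4,8-diol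
Conditions: Bu4NF, THF, 0 °C; neutral work-up, used directly
Reagents that add atoms: none
Why: Fluoride cleavage of both triethylsilyl ethers; acid is avoided because 1-(1-hydroxyalkyl)cyclopropanols undergo pinacol-type ring expansion.

Step 10
Reactants: 18 (2Z,4S,5E,8R)-8-(1-hydroxycyclopropyl)-2-iodonona-2,5-diene-4,8-diol
Product: 20 (2R,4E,6S,7Z)-2,6-dihydroxy-2,8-dimethylcyclodeca-4,7-dien-1-one, via palladacycle 19 (not isolated)
Conditions: Pd(OAc)2 (15 mol%), XPhos (30 mol%), Cs2CO3, PhMe, 60 °C, syringe-pump addition of 18 (final 2 mM)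
Reagents that add atoms: none
Why: Proposed new method: zerovalent palladium inserts into the C4–I bond of 18 with retention of the Z geometry, carbonate-assisted exchange of iodide for the cyclopropanol oxygen is followed by β-carbon elimination, which opens the three-membered ring (about 27 kcal/mol of strain) to palladacycle 19 with C3 and C4 on the metal, and C(sp3)–C(sp2) reductive elimination forms C3–C4. The closest known reaction type is the intermolecular palladium-catalysed cross-coupling of cyclopropanol-derived ketone homoenolates with aryl halides; the new elements are the alkenyl iodide partner and the macrocyclizing mode. The ten-membered ring closes by reductive elimination from the eleven-membered palladacycle 19, and no new stereocentre is formed: C6 and C10 are spectators and the olefin geometry is that of the iodide. The two ring CH2 groups of the cyclopropanol are constitutionally equivalent, so either β-carbon elimination gives the same homoenolate and there is no regiochemical question. The selectivity needed is reductive elimination over β-hydride elimination (vinyl ketone plus hydrodeiodination) and over bimolecular coupling; the bulky biaryl phosphine should speed reductive elimination, slow addition keeps the substrate dilute, and the Z olefin, the E olefin and the fully substituted C10 act as turn elements that bring C3 near C4. The free C6 and C10 hydroxyls should be tolerated because only the strained cyclopropanolate undergoes C–C cleavage at this temperature, and the E C7=C8 olefin cannot be carbopalladated without forming a four-membered or 5-endo ring.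

Step 11
Reactants: 20 (2R,4E,6S,7Z)-2,6-dihydroxy-2,8-dimethylcyclodeca-4,7-dien-1-one
Product: 21 (1R,3R,7Z,9R,10R)-3,9-dihydroxy-3,7-dimethyl-11-oxabicyclo[8.1.0]undec-7-en-4-one
Conditions: Ti(OiPr)4, D-(−)-diisopropyl tartrate, tBuOOH, 4 Å molecular sieves, CH2Cl2, −20 °C
Reagents that add atoms: tert-butyl hydroperoxide, CC(C)(C)OO
Why: Sharpless asymmetric epoxidation of a secondary allylic alcohol in its matched sense: with the D-(−)-tartrate the C6 carbinol of 20 is the fast-reacting configuration for the E C7=C8 olefin and should give the erythro epoxide (7R,8R) from the peripheral face, while the Z trisubstituted C4=C5 olefin is both mismatched and of the slow class (cis substituent C3).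

Step 12
Reactants: 21 (1R,3R,7Z,9R,10R)-3,9-dihydroxy-3,7-dimethyl-11-oxabicyclo[8.1.0]undec-7-en-4-one; 22 (diethoxyphosphoryl)acetic acid
Product: 23 (1R,3R,7Z,9R,10S)-3-hydroxy-3,7-dimethyl-4-oxo-11-oxabicyclo[8.1.0]undec-7-en-9-yl (diethoxyphosphoryl)acetate
Conditions: DCC, cat. DMAP, CH2Cl2, 0 °C to rt
Reagents that add atoms: none
Why: Steglich esterification; only the secondary C6 hydroxyl should be acylated, the tertiary C10 hydroxyl next to the ketone being too hindered.

Step 13
Reactants: 23 (1R,3R,7Z,9R,10S)-3-hydroxy-3,7-dimethyl-4-oxo-11-oxabicyclo[8.1.0]undec-7-en-9-yl (diethoxyphosphoryl)acetate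
Product: 25 (3aR,4R,6R,10Z,11aR)-4,6-dihydroxy-6,10-dimethyl-3-methylidene-3a,4,5,6,8,9-hexahydrocyclodeca[b]furan-2,7(3H,11aH)-dione, via phosphonate enolate 24 (not isolated)
Conditions: LiN(SiMe3)2 (1.05 equiv), THF, −78 °C to rt; then (CH2O)n, 0 °C to rt
Reagents that add atoms: formaldehyde (as paraformaldehyde), C=O
Why: Intramolecular alkylation of the phosphonoacetate carbanion by the epoxide (5-exo attack at C7 anti to the C7–O bond, which the erythro relation places opposite the ester oxygen) inverts C7 and gives the trans-fused lactone with the C8 carbinol retained; proton transfer gives enolate 24, and Horner–Wadsworth–Emmons reaction with formaldehyde installs C13, the phosphonate being far more acidic than the C2 ketone protons.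

Step 14
Reactants: 25 (3aR,4R,6R,10Z,11aR)-4,6-dihydroxy-6,10-dimethyl-3-methylidene-3a,4,5,6,8,9-hexahydrocyclodeca[b]furan-2,7(3H,11aH)-dione; 26 3-methylbutanoic anhydride
Product: 27 (3aR,4R,6R,10Z,11aR)-6-hydroxy-6,10-dimethyl-3-methylidene-2,7-dioxo-2,3,3a,4,5,6,7,8,9,11a-decahydrocyclodeca[b]furan-4-yl 3-methylbutanoate
Conditions: Et3N, cat. DMAP, CH2Cl2, 0 °C
Reagents that add atoms: none
Why: DMAP-catalysed acylation of the secondary C8 hydroxyl; the tertiary C10 hydroxyl should not react, and the short, cold reaction limits translactonization and acyl migration.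

## Compound list

1 | (S)-lactic acid | C[C@H](O)C(=O)O | starting material
2 | pivalaldehyde (2,2-dimethylpropanal) | CC(C)(C)C=O | starting material
3 | (2S,5S)-2-tert-butyl-5-methyl-1,3-dioxolan-4-one | C[C@@H]1O[C@H](C(C)(C)C)OC1=O | intermediate
4 | propargyl bromide (3-bromoprop-1-yne) | C#CCBr | starting material
5 | lithium (2S)-2-tert-butyl-5-methyl-1,3-dioxol-4-olate (enolate of 3) | CC1=C(O[Li])O[C@@H](C(C)(C)C)O1 | intermediate (not isolated)
6 | (2S,5R)-2-tert-butyl-5-methyl-5-(prop-2-yn-1-yl)-1,3-dioxolan-4-one | C[C@]1(CC#C)O[C@H](C(C)(C)C)OC1=O | intermediate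
7 | lithium (2S,5R)-2-tert-butyl-4,5-dimethyl-5-(3-lithioprop-2-yn-1-yl)-1,3-dioxolan-4-olate (hemiketal carbon unassigned) | [Li]OC1(C)O[C@@H](C(C)(C)C)O[C@]1(C)CC#C[Li] | intermediate (not isolated)
8 | (3R)-3-hydroxy-3-methylhex-5-yn-2-one | CC(=O)[C@](C)(O)CC#C | intermediate
9 | (3R)-3-methyl-2,3-bis(triethylsilyloxy)hex-1-en-5-yne | C=C(O[Si](CC)(CC)CC)[C@](C)(O[Si](CC)(CC)CC)CC#C | intermediate
10 | triethyl({1-[(2R)-2-(triethylsilyloxy)pent-4-yn-2-yl]cyclopropyl}oxy)silane | C#CC[C@@](C)(O[Si](CC)(CC)CC)C1(O[Si](CC)(CC)CC)CC1 | intermediate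
11 | but-2-yn-1-ol | CC#CCO | starting material
12 | sodium 2,2-bis(2-methoxyethoxy)-3-methyl-2,5-dihydro-1,2-oxaluminol-2-uide (cyclic alkenylalanate) | CC1=CCO[Al-]1(OCCOC)OCCOC.[Na+] | intermediate (not isolated)
13 | (2Z)-3-iodobut-2-en-1-ol | C/C(I)=C/CO | intermediate
14 | (2Z)-3-iodobut-2-enal | C/C(I)=C/C=O | intermediate
15 | dicyclohexyl{(1E,4R)-4-(triethylsilyloxy)-4-[1-(triethylsilyloxy)cyclopropyl]pent-1-en-1-yl}borane | C1CCC(CC1)B(/C=C/C[C@@](C)(O[Si](CC)(CC)CC)C2(O[Si](CC)(CC)CC)CC2)C3CCCCC3 | intermediate (not isolated)
16 | methyl{(1E,4R)-4-(triethylsilyloxy)-4-[1-(triethylsilyloxy)cyclopropyl]pent-1-en-1-yl}zinc | C[Zn]/C=C/C[C@@](C)(O[Si](CC)(CC)CC)C1(O[Si](CC)(CC)CC)CC1 | intermediate (not isolated)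
17 | (2Z,4S,5E,8R)-2-iodo-8-(triethylsilyloxy)-8-[1-(triethylsilyloxy)cyclopropyl]nona-2,5-dien-4-ol | C/C(I)=C/[C@@H](O)/C=C/C[C@@](C)(O[Si](CC)(CC)CC)C1(O[Si](CC)(CC)CC)CC1 | intermediate
18 | (2Z,4S,5E,8R)-8-(1-hydroxycyclopropyl)-2-iodonona-2,5-diene-4,8-diol | C/C(I)=C/[C@@H](O)/C=C/C[C@@](C)(O)C1(O)CC1 | intermediate
19 | eleven-membered palladacycle with C3 and C4 on palladium (ring-opened homoenolate; phosphine not drawn) | C/C1=C/[C@@H](O)/C=C/C[C@@](C)(O)C(=O)CC[Pd]1 | intermediate (not isolated)
20 | (2R,4E,6S,7Z)-2,6-dihydroxy-2,8-dimethylcyclodeca-4,7-dien-1-one | C/C1=C/[C@@H](O)/C=C/C[C@@](C)(O)C(=O)CC1 | intermediate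
21 | (1R,3R,7Z,9R,10R)-3,9-dihydroxy-3,7-dimethyl-11-oxabicyclo[8.1.0]undec-7-en-4-one | C/C1=C/[C@@H](O)[C@H]2O[C@@H]2C[C@@](C)(O)C(=O)CC1 | intermediate
22 | (diethoxyphosphoryl)acetic acid | CCOP(=O)(CC(=O)O)OCC | starting material
23 | (1R,3R,7Z,9R,10S)-3-hydroxy-3,7-dimethyl-4-oxo-11-oxabicyclo[8.1.0]undec-7-en-9-yl (diethoxyphosphoryl)acetate | C/C1=C/[C@@H](OC(=O)CP(=O)(OCC)OCC)[C@H]2O[C@@H]2C[C@@](C)(O)C(=O)CC1 | intermediate
24 | lithium enolate of diethyl [(3aR,4R,6R,10Z,11aR)-4,6-dihydroxy-6,10-dimethyl-2,7-dioxo-2,3,3a,4,5,6,7,8,9,11a-decahydrocyclodeca[b]furan-3-yl]phosphonate | CCOP(=O)(OCC)C1=C(O[Li])O[C@@H]2/C=C(/C)CCC(=O)[C@](C)(O)C[C@@H](O)[C@@H]12 | intermediate (not isolated)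
25 | (3aR,4R,6R,10Z,11aR)-4,6-dihydroxy-6,10-dimethyl-3-methylidene-3a,4,5,6,8,9-hexahydrocyclodeca[b]furan-2,7(3H,11aH)-dione | C=C1C(=O)O[C@@H]2/C=C(/C)CCC(=O)[C@](C)(O)C[C@@H](O)[C@@H]12 | intermediate
26 | 3-methylbutanoic anhydride (isovaleric anhydride) | CC(C)CC(=O)OC(=O)CC(C)C | starting material
27 | (3aR,4R,6R,10Z,11aR)-6-hydroxy-6,10-dimethyl-3-methylidene-2,7-dioxo-2,3,3a,4,5,6,7,8,9,11a-decahydrocyclodeca[b]furan-4-yl 3-methylbutanoate | C=C1C(=O)O[C@@H]2/C=C(/C)CCC(=O)[C@](C)(O)C[C@@H](OC(=O)CC(C)C)[C@@H]12 | target

## Step count and least certain steps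

Total step count: 14. Longest linear sequence: 12 steps (steps 1–5 and 8–14); steps 6–7 make the second fragment.

**Step 10 (key step, proposed new method).** Most likely failure: β-hydride elimination of the palladium homoenolate (vinyl ketone and hydrodeiodination) or bimolecular coupling outrunning the slow macrocyclic reductive elimination; oxidation of the bis-allylic C6 carbinol by the alkenylpalladium species is a further drain. Fallback (known chemistry, the order of the two fragment unions is reversed):

- Setting out from 10, Bu4NF gives (R)-1-(2-hydroxypent-4-yn-2-yl)cyclopropan-1-ol F1.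
- N-Iodosuccinimide opens the cyclopropanol to the β-iodo ketone (4R)-4-hydroxy-1-iodo-4-methylhept-6-yn-3-one F2.
- Zinc insertion and intermolecular Negishi coupling (Pd(PPh3)4) with iodide 13 give (4R,8Z)-4,10-dihydroxy-4,8-dimethyldec-8-en-1-yn-5-one F3.
- MnO2 oxidizes the allylic alcohol to the ynal (2Z,7R)-7-hydroxy-3,7-dimethyl-6-oxodec-2-en-9-ynal F4.
- The ring is then closed at C6–C7 by the intramolecular version of step 8 (Cy2BH, then Me2Zn and (−)-MIB at high dilution), a macrocyclization mode known for ω-alkynals, which returns to the route at 20.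

**Step 11.** Most likely failure: poor facial or site selectivity of the directed epoxidation, because the conformation of the ten-membered ring, not the reagent, may decide which face of C7=C8 (or whether C4=C5) meets the titanium peroxide. Fallback (epoxidation before ring closure):

- Setting out from 17, the same titanium–tartrate conditions on the open chain, where the iodine deactivates C4=C5 and the matched acyclic case is reliable, give the epoxy alcohol (2Z,4R)-2-iodo-4-hydroxy bis-silyl ether F5.
- Bu4NF buffered with AcOH gives the epoxy triol F6, which is cyclized under the conditions of step 10 and returns at 21.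
- This order exposes a cyclopropanol four atoms from an epoxide to base, which is why it is the fallback and not the plan.

**Step 13.** Most likely failure: slow or 6-endo epoxide opening if the macrocycle cannot hold the ester oxygen anti to the C7–O bond, or attack of the liberated C8 alkoxide on the lactone or the phosphonate before proton transfer. Fallback (softer nucleophile, decarboxylative methylenation):

- Setting out from 21, esterification with mono-allyl malonate (DCC) gives the malonate F7.
- Cs2CO3 closes the lactone to the α-(allyloxycarbonyl) lactone F8.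
- Pd(PPh3)4/morpholine removes the allyl group to give the acid F9.
- Aqueous formaldehyde/Et2NH effects decarboxylative methylenation and returns at 25.

**Step 8.** Most likely failure: erosion of enantioselectivity by uncatalysed background addition, Z-to-E isomerization of the β-iodo enal before addition, or competing methyl transfer from zinc. Fallback (alkyne addition, then trans reduction):

- Setting out from 10 and 14, a Me2Zn/ProPhenol-catalysed alkynylation gives the propargylic alcohol (2Z,4R,8R)-2-iodo-8-(triethylsilyloxy)-8-[1-(triethylsilyloxy)cyclopropyl]non-2-en-5-yn-4-ol F10.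
- Hydroxyl-directed trans-hydroalumination with NaAlH2(OCH2CH2OCH3)2 and protonolysis returns at 17.

**Step 3.** Most likely failure: over-addition after premature collapse of the hemiketal, and consumption of methyllithium by released pivalaldehyde. Fallback (acyl transfer through an amide):

- Setting out from 6, Me(MeO)NH·HCl/iPrMgCl gives the Weinreb amide (2R)-2-hydroxy-N-methoxy-N,2-dimethylpent-4-ynamide F11.
- MeMgBr returns at 8.

## Further compounds

F1 | step 10 | (R)-1-(2-hydroxypent-4-yn-2-yl)cyclopropan-1-ol | C#CC[C@@](C)(O)C1(O)CC1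
F2 | step 10 | (4R)-4-hydroxy-1-iodo-4-methylhept-6-yn-3-one | ICCC(=O)[C@](C)(O)CC#C
F3 | step 10 | (4R,8Z)-4,10-dihydroxy-4,8-dimethyldec-8-en-1-yn-5-one | C#CC[C@@](C)(O)C(=O)CC/C(C)=C\CO
F4 | step 10 | (2Z,7R)-7-hydroxy-3,7-dimethyl-6-oxodec-2-en-9-ynal | C#CC[C@@](C)(O)C(=O)CC/C(C)=C\C=O
F5 | step 11 | (1R,2Z)-3-iodo-1-[(2R,3R)-3-{(2R)-2-(triethylsilyloxy)-2-[1-(triethylsilyloxy)cyclopropyl]propyl}oxiran-2-yl]but-2-en-1-ol | C/C(I)=C/[C@@H](O)[C@H]1O[C@@H]1C[C@@](C)(O[Si](CC)(CC)CC)C1(O[Si](CC)(CC)CC)CC1
F6 | step 11 | (1R,2Z)-1-[(2R,3R)-3-{(2R)-2-hydroxy-2-(1-hydroxycyclopropyl)propyl}oxiran-2-yl]-3-iodobut-2-en-1-ol | C/C(I)=C/[C@@H](O)[C@H]1O[C@@H]1C[C@@](C)(O)C1(O)CC1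
F7 | step 13 | (1R,3R,7Z,9R,10S)-3-hydroxy-3,7-dimethyl-4-oxo-11-oxabicyclo[8.1.0]undec-7-en-9-yl prop-2-en-1-yl propanedioate | C/C1=C/[C@@H](OC(=O)CC(=O)OCC=C)[C@H]2O[C@@H]2C[C@@](C)(O)C(=O)CC1
F8 | step 13 | prop-2-en-1-yl (3aR,4R,6R,10Z,11aR)-4,6-dihydroxy-6,10-dimethyl-2,7-dioxo-2,3,3a,4,5,6,7,8,9,11a-decahydrocyclodeca[b]furan-3-carboxylate (C3 epimers) | C=CCOC(=O)C1C(=O)O[C@@H]2/C=C(/C)CCC(=O)[C@](C)(O)C[C@@H](O)[C@@H]12
F9 | step 13 | (3aR,4R,6R,10Z,11aR)-4,6-dihydroxy-6,10-dimethyl-2,7-dioxo-2,3,3a,4,5,6,7,8,9,11a-decahydrocyclodeca[b]furan-3-carboxylic acid (C3 epimers) | OC(=O)C1C(=O)O[C@@H]2/C=C(/C)CCC(=O)[C@](C)(O)C[C@@H](O)[C@@H]12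
F10 | step 8 | (2Z,4R,8R)-2-iodo-8-(triethylsilyloxy)-8-[1-(triethylsilyloxy)cyclopropyl]non-2-en-5-yn-4-ol | C/C(I)=C/[C@@H](O)C#CC[C@@](C)(O[Si](CC)(CC)CC)C1(O[Si](CC)(CC)CC)CC1
F11 | step 3 | (2R)-2-hydroxy-N-methoxy-N,2-dimethylpent-4-ynamide | C#CC[C@@](C)(O)C(=O)N(C)OC
A1 | alternative 1 | methyl (2Z,4R,6R,10Z)-2-(bromomethyl)-6-hydroxy-6,10-dimethyl-4-(3-methylbutanoyloxy)-7,12-dioxododeca-2,10-dienoate | COC(=O)/C(CBr)=C/[C@H](OC(=O)CC(C)C)C[C@@](C)(O)C(=O)CC/C(C)=C\C=O
A2 | alternative 2 | (1R,3R)-1-[(2R,3R)-2-ethenyl-4-methylidene-5-oxooxolan-3-yl]-3-hydroxy-3,7-dimethyl-4-oxooct-7-en-1-yl 3-methylbutanoate | C=C[C@H]1OC(=O)C(=C)[C@@H]1[C@H](OC(=O)CC(C)C)C[C@@](C)(O)C(=O)CCC(C)=C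
A3 | alternative 3 | (3aR,4R,6E,10Z,11aR)-6,10-dimethyl-3-methylidene-2-oxo-2,3,3a,4,5,8,9,11a-octahydrocyclodeca[b]furan-4-yl 3-methylbutanoate (heliangolide diene) | C=C1C(=O)O[C@@H]2/C=C(/C)CC/C=C(\C)C[C@@H](OC(=O)CC(C)C)[C@@H]12
A4 | alternative 3 | 1,10-epoxide of A3 with the C10 oxygen in the configuration of 27 | C=C1C(=O)O[C@@H]2/C=C(/C)CC[C@H]3O[C@]3(C)C[C@@H](OC(=O)CC(C)C)[C@@H]12
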